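**Plan**
- Retrosynthesis: the ring B carboxyl goes back to a formyl group and then to C–H; the two silyl ethers come off; ring A is cut at its acyl C–O bond and at its C1–C6 bond, leaving a benzylic alcohol and a diketo-dioxinone, itself cut into a dioxinone, one methyl and two acetyl units.
- Feature used: ring A (C1 carboxyl-bearing, C2 OH, C3 CH3, C4 OH, C5 H, C6 CH3) has oxygen on C2, C4 and the ester carbon and a methyl on C6. This is the pattern of a folded 4-methyl-3,5,7-trioxooctanoate, so the hindered 2,6-disubstituted ester can be made before the ring exists.
- Forward: the dioxinone chain is built in three steps and the ring B alcohol in three; acylketene capture joins them and aldol folding closes ring A; desilylation, formylation of ring B and chlorite oxidation complete ring B.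
- The carboxyl enters last and cold, because an acid ortho to the benzylic ester can lactonise to a phthalide; ring B is symmetric until then, so formylation has no regiochemical choice within that ring.
- Stereochemistry: the target has no stereocentre; the single CH(CH3) centre of 3, 4, 9 and 10 is labile, racemic, and ends as sp2 C3 of ring A.

Key step: step 7

Remark on the chemistry: the 1,3-dicarbonyl compounds 3, 4, 9 and 10 are drawn as keto tautomers although they should exist largely as enols; 3,5-dihydroxy-4-methylbenzoic acid is assumed to be purchasable.

**Step 1**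
Reactants: 1 2,2,6-trimethyl-4H-1,3-dioxin-4-one
Product: 2 6-ethyl-2,2-dimethyl-4H-1,3-dioxin-4-one
Conditions: LiN(iPr)2, THF, −78 °C; MeI, DMPU, −78 → −40 °C
Reagents that add atoms: iodomethane, CI
Why: The lithium dienolate of the vinylogous ester should be alkylated by the reactive halide at the exocyclic γ-carbon when a polar additive loosens the ion pair, a known γ-alkylation of dioxinone dienolates that creates no stereocentre.

**Step 2**
Reactants: 2 6-ethyl-2,2-dimethyl-4H-1,3-dioxin-4-one
Product: 3 racemic 2,2-dimethyl-6-(3-oxobutan-2-yl)-4H-1,3-dioxin-4-one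
Conditions: LiN(SiMe3)2, THF, −78 °C; AcCl (0.5 equiv), −78 °C; 1 M HCl quench
Reagents that add atoms: acetyl chloride, CC(=O)Cl
Why: C-Acylation of the lithium dienolate at its γ-carbon (vinylogous Claisen condensation) is the standard entry to keto-dioxinones; half of the dienolate acts as base for the more acidic product and returns as 2, and the new CH(CH3) centre forms racemic and stays labile.

**Step 3**
Reactants: 3 racemic 2,2-dimethyl-6-(3-oxobutan-2-yl)-4H-1,3-dioxin-4-one
Product: 4 racemic 6-(3,5-dioxohexan-2-yl)-2,2-dimethyl-4H-1,3-dioxin-4-one
Conditions: LiN(iPr)2 (2.1 equiv), THF, −78 °C; MeC(O)N(OMe)Me, −78 → −20 °C; cold 1 M HCl quench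
Reagents that add atoms: N-methoxy-N-methylacetamide, CC(=O)N(C)OC
Why: Double deprotonation should give a dianion whose terminal methyl carbanion is the more basic and nucleophilic site, and its Claisen-type C-acylation by the N-methoxy-N-methyl amide stops at a chelated adduct that releases the 1,3-diketone only on acidic quench.

**Step 4**
Reactants: 5 3,5-dihydroxy-4-methylbenzoic acid
Product: 6 methyl 3,5-dihydroxy-4-methylbenzoate
Conditions: MeOH, H2SO4 (cat.), reflux
Reagents that add atoms: methanol, CO
Why: Fischer esterification in excess methanol should convert the unhindered acid into its methyl ester and leave the phenols untouched.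

**Step 5**
Reactants: 6 methyl 3,5-dihydroxy-4-methylbenzoate
Product: 7 methyl 3,5-bis(tert-butyldimethylsilyloxy)-4-methylbenzoate
Conditions: TBSCl (2.4 equiv), imidazole, DMF, rt
Reagents that add atoms: tert-butyldimethylsilyl chloride, CC(C)(C)[Si](C)(C)Cl
Why: Imidazole-promoted silylation of phenols is routine and masks both hydroxyls, so that only the benzylic alcohol can later capture the ketene.

**Step 6**
Reactants: 7 methyl 3,5-bis(tert-butyldimethylsilyloxy)-4-methylbenzoate
Product: 8 [3,5-bis(tert-butyldimethylsilyloxy)-4-methylphenyl]methanol
Conditions: iBu2AlH (2.5 equiv), CH2Cl2, −78 → 0 °C; aq. potassium sodium tartrate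
Reagents that add atoms: none
Why: Reduction of the benzoate ester by the aluminium hydride should give the benzylic alcohol, and aryl silyl ethers tolerate this non-nucleophilic hydride at low temperature.

**Step 7**
Reactants: 4 racemic 6-(3,5-dioxohexan-2-yl)-2,2-dimethyl-4H-1,3-dioxin-4-one; 8 [3,5-bis(tert-butyldimethylsilyloxy)-4-methylphenyl]methanol
Product: 11 3,5-bis(tert-butyldimethylsilyloxy)-4-methylbenzyl 2,4-dihydroxy-3,6-dimethylbenzoate, via acylketene 9 (not isolated), via triketo ester 10 (not isolated)
Conditions: 4 (1.2 equiv) added slowly to 8 in PhMe, 110 °C; then Et3N, CH2Cl2, rt; AcOH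
Reagents that add atoms: none
Why: At 110 °C the dioxinone should undergo retro-[4+2] cycloreversion, expelling acetone to leave acylketene 9, whose ketene carbon is attacked by the primary hydroxyl of 8 to form the acyl C–O bond of triketo ester 10 under neutral conditions, before the two ortho substituents that would block esterification of a benzoic acid exist. Triethylamine then enolises C2 of the chain (the methylene between the ester and the C3 ketone), which adds to the C7 methyl ketone in a 6-(enolendo)-exo-trig aldol closure forming the ring A C1–C6 bond; loss of water and enolisation of the two remaining ketones give the resorcinol. The closest known reaction type is the thermolysis of diketo-dioxinones in the presence of an alcohol followed by base-mediated aromatisation to resorcylate esters. No stereocentre is created, and the labile CH(CH3) centre becomes sp2 C3 of ring A. The step needs capture by the alcohol to beat internal capture of the ketene by the C5 enol oxygen (pyranone formation), which the unhindered primary hydroxyl of 8, kept concentrated while 4 is fed in slowly, should secure; it also needs the aldol mode to beat Claisen attack of C6 on the ester, which holds under a weak amine base because the methyl ketone is the better acceptor, C8 is not deprotonated and the methyl-bearing C4 has only four-membered alternatives. The alcohol carries no carboxyl group and so cannot lactonise, and an amine in an aprotic solvent should leave the aryl silyl ethers and the new ester intact.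

**Step 8**
Reactants: 11 3,5-bis(tert-butyldimethylsilyloxy)-4-methylbenzyl 2,4-dihydroxy-3,6-dimethylbenzoate
Product: 12 3,5-dihydroxy-4-methylbenzyl 2,4-dihydroxy-3,6-dimethylbenzoate
Conditions: Bu4NF, AcOH, THF, 0 °C
Reagents that add atoms: none
Why: Fluoride cleaves aryl silyl ethers rapidly through the strong Si–F bond, and the acetic acid buffer keeps phenoxide basicity low so that the hindered benzylic ester should survive.

**Step 9**
Reactants: 12 3,5-dihydroxy-4-methylbenzyl 2,4-dihydroxy-3,6-dimethylbenzoate
Product: 14 2-formyl-3,5-dihydroxy-4-methylbenzyl 2,4-dihydroxy-3,6-dimethylbenzoate, via aryl iminium chloride 13 (not isolated)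
Conditions: POCl3 (1.2 equiv), DMF, MeCN, 0 °C → rt; then H2O, rt
Reagents that add atoms: N,N-dimethylformamide, CN(C)C=O; water, O
Why: In this Vilsmeier–Haack formylation the chloroiminium ion should attack the alkylated resorcinol ring B at either of its two equivalent free positions (ortho to one OH, para to the other), while ring A is deactivated by its ester, and hydrolysis of iminium 13 and of any aryl formate on work-up gives the aldehyde.

**Step 10**
Reactants: 14 2-formyl-3,5-dihydroxy-4-methylbenzyl 2,4-dihydroxy-3,6-dimethylbenzoate
Product: 15 6-[(2,4-dihydroxy-3,6-dimethylbenzoyl)oxymethyl]-2,4-dihydroxy-3-methylbenzoic acid (target)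
Conditions: NaClO2, H2NSO3H, dioxane/H2O, 0 °C; cold extractive work-up, no base, no heating
Reagents that add atoms: sodium chlorite, [Na+].[O-]Cl=O
Why: Chlorite oxidation of a hydroxybenzaldehyde with sulfamic acid as hypochlorite scavenger (Lindgren variant of the Pinnick oxidation) should give the acid at 0 °C in a mildly acidic medium, conditions chosen so that the phenolic rings are not chlorinated and the ortho carboxyl does not lactonise onto the benzylic carbon.

**Compound list**
1 | 2,2,6-trimethyl-4H-1,3-dioxin-4-one | CC1=CC(=O)OC(C)(C)O1 | starting material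
2 | 6-ethyl-2,2-dimethyl-4H-1,3-dioxin-4-one | CCC1=CC(=O)OC(C)(C)O1 | intermediate
3 | racemic 2,2-dimethyl-6-(3-oxobutan-2-yl)-4H-1,3-dioxin-4-one | CC(=O)C(C)C1=CC(=O)OC(C)(C)O1 | intermediate
4 | racemic 6-(3,5-dioxohexan-2-yl)-2,2-dimethyl-4H-1,3-dioxin-4-one [6-(1-methyl-2,4-dioxopentyl) dioxinone] | CC(=O)CC(=O)C(C)C1=CC(=O)OC(C)(C)O1 | intermediate
5 | 3,5-dihydroxy-4-methylbenzoic acid | Cc1c(O)cc(cc1O)C(=O)O | starting material
6 | methyl 3,5-dihydroxy-4-methylbenzoate | COC(=O)c1cc(O)c(C)c(O)c1 | intermediate
7 | methyl 3,5-bis(tert-butyldimethylsilyloxy)-4-methylbenzoate | COC(=O)c1cc(O[Si](C)(C)C(C)(C)C)c(C)c(O[Si](C)(C)C(C)(C)C)c1 | intermediate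
8 | [3,5-bis(tert-butyldimethylsilyloxy)-4-methylphenyl]methanol | Cc1c(O[Si](C)(C)C(C)(C)C)cc(CO)cc1O[Si](C)(C)C(C)(C)C | intermediate
9 | acylketene, racemic 4-methyl-3,5,7-trioxooct-1-en-1-one (formed in the flask) | CC(=O)CC(=O)C(C)C(=O)C=C=O | intermediate
10 | triketo ester, racemic 3,5-bis(tert-butyldimethylsilyloxy)-4-methylbenzyl 4-methyl-3,5,7-trioxooctanoate (formed in the flask) | CC(=O)CC(=O)C(C)C(=O)CC(=O)OCc1cc(O[Si](C)(C)C(C)(C)C)c(C)c(O[Si](C)(C)C(C)(C)C)c1 | intermediate
11 | 3,5-bis(tert-butyldimethylsilyloxy)-4-methylbenzyl 2,4-dihydroxy-3,6-dimethylbenzoate | Cc1cc(O)c(C)c(O)c1C(=O)OCc1cc(O[Si](C)(C)C(C)(C)C)c(C)c(O[Si](C)(C)C(C)(C)C)c1 | intermediate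
12 | 3,5-dihydroxy-4-methylbenzyl 2,4-dihydroxy-3,6-dimethylbenzoate | Cc1cc(O)c(C)c(O)c1C(=O)OCc1cc(O)c(C)c(O)c1 | intermediate
13 | aryl iminium chloride, N-[[2-[(2,4-dihydroxy-3,6-dimethylbenzoyl)oxymethyl]-4,6-dihydroxy-5-methylphenyl]methylidene]-N-methylmethanaminium chloride (formed in the flask) | Cc1cc(O)c(C)c(O)c1C(=O)OCc1cc(O)c(C)c(O)c1C=[N+](C)C.[Cl-] | intermediate
14 | 2-formyl-3,5-dihydroxy-4-methylbenzyl 2,4-dihydroxy-3,6-dimethylbenzoate | Cc1cc(O)c(C)c(O)c1C(=O)OCc1cc(O)c(C)c(O)c1C=O | intermediate
15 | 6-[(2,4-dihydroxy-3,6-dimethylbenzoyl)oxymethyl]-2,4-dihydroxy-3-methylbenzoic acid | Cc1cc(O)c(C)c(O)c1C(=O)OCc1cc(O)c(C)c(O)c1C(=O)O | target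

**Step count**
Total: 10 steps. Longest linear sequence: 7 steps (steps 1, 2, 3, 7, 8, 9, 10; the alcohol branch through steps 4, 5, 6 is equally long).

**Steps most likely to fail**

Step 7. The acylketene may be captured by its own C5 enol oxygen faster than by the alcohol, or the triketo ester may fold by Claisen attack on the ester with loss of the alcohol. The fallback sets out from 8 and comes back at 11. Ring A is bought ready-made as 2,4-dihydroxy-3,6-dimethylbenzoic acid (Cc1cc(O)c(C)c(O)c1C(=O)O) and joined to 8 by Mitsunobu esterification (PPh3, DIAD, THF, 0 °C). There the carboxylate attacks the activated benzylic carbon, so the alkyl C–O bond is formed in place of the hindered acyl C–O bond, and the far less acidic phenols should not compete. This should give 11 directly without any new compound on the way.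

Step 10. Chlorination or oxidation of the electron-rich phenolic rings by hypochlorous acid or chlorine dioxide may outrun the scavenger. The fallback sets out from 12 and comes back at 15, leaving out 13 and 14. Ring B is carboxylated directly with magnesium methyl carbonate, MeOMgOCO2Me, in DMF at 110–120 °C with a short contact time and a cold acidic work-up. The magnesium phenoxide delivers CO2 to the position ortho to OH, as known for alkylresorcinols, ring A being deactivated by its ester. The price is heat in a basic medium, which is why this is not the main route.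

Step 1. Proton exchange between dienolate and product may cause double methylation, attack at the α-carbon, or self-condensation of the dienolate with unreacted dioxinone. The fallback sets out from 1 and comes back at 3 by reversing the order. Compound 1 is first C-acetylated (LiN(SiMe3)2, AcCl, THF, −78 °C) to 2,2-dimethyl-6-(2-oxopropyl)-4H-1,3-dioxin-4-one F1. Its doubly activated methylene is then methylated (K2CO3, MeI, acetone, rt) to give 3, so the methyl group enters by alkylation of a stabilised enolate and not of the dienolate.

**Further compounds**
F0 | step 7 | none | none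
F0 | step 10 | none | none
F1 | step 1 | 2,2-dimethyl-6-(2-oxopropyl)-4H-1,3-dioxin-4-one | CC(=O)CC1=CC(=O)OC(C)(C)O1
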